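Remark: the target has no stereocenter. Compounds 1, 2 and 5 are taken as catalogue chemicals, and 4 is made rather than bought.

**Numbering used throughout**

- 1: 1,2,3-tribromobenzene
- 2: bis(pinacolato)diboron
- 3: pinacol boronate of 1 (not isolated)
- 4: 3,4,5-tribromophenol
- 5: diphenyliodonium triflate
- 6: 1,2,3-tribromo-5-phenoxybenzene
- 7: arylmagnesium chloride from 6 (not isolated)
- 8: its dimethyl boronate (not isolated)
- 9: 2,3,4-tribromo-6-phenoxyphenol
- 10: target

Atom labels follow the target in every intermediate. Ring A: C1 (hydroxyl carbon), C2 (ether carbon), C3 (C–H), C4, C5, C6 (bromines). Ring B: C1' (ether carbon), C2' and C4' (bromines).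

## Analysis of the target

Compound 10 is a pentabrominated 2-phenoxyphenol: two benzene rings joined through one ether oxygen, with no stereocenter and no ring to construct. The phenol is acidic and easily oxidised. The five C–Br bonds exclude hydrogenolysis, halogen–metal exchange reagents used without discrimination, hot copper or palladium couplings, and any long-lived ortho-bromoaryl anion that can lose bromide to an aryne. The difficulty is one of regiochemistry only. The ring B bromines lie ortho and para to the ether oxygen and are easy to place. The C5 bromine of ring A, however, is meta to the hydroxyl and wedged between two other bromines, so electrophilic bromination of a phenol cannot deliver the C4–C5–C6 array cleanly. The strategy rests on what is left of ring A when the C1 hydroxyl is removed in thought: a 3,4,5-tribromophenyl ether with a mirror plane through C2 and C5. Its only two C–H bonds, C1–H and C3–H, are equivalent, and each lies between the ether oxygen and a bromine, which makes them the most acidic hydrogens of the molecule. Deprotonation there and conversion of the carbon–metal bond into a carbon–oxygen bond installs the hydroxyl with no regiochemical choice to make.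

## Retrosynthetic reasoning

**10 to 9.** The C2'–Br and C4'–Br bonds of ring B are cut first. They sit ortho and para to the ether oxygen, so electrophilic bromination can make them. In 9 every position ortho or para to the hydroxyl is already occupied. The one ring A hydrogen left, C3–H, is ortho to the ether oxygen and therefore not wholly unactivated, but it is crowded between that oxygen and the C4 bromine on a ring carrying three deactivating halogens. Leaving ring B as plain phenyl until the end also keeps a C3'–H flanked by two bromines out of the metalation step. The forward reaction has to place exactly two bromines on ring B and stop.

**9 to 6.** The C1–O bond of the hydroxyl is cut back to C1–H. This is the only disconnection that turns ring A into a symmetric fragment: in 6 the hydrogens at C1 and C3 are identical, so the hydroxylation cannot give a regioisomer. The forward reaction is a deprotonation by a hindered magnesium amide to give 7, capture by a borate ester to give 8, and peroxide oxidation of the C–B bond. It has to form the aryl–metal bond without losing the neighbouring bromide and without touching ring B.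

**6 to 4 and 5.** The ether is cut at O–C1', between the oxygen and ring B, not at O–C2. Ring A then carries the oxygen as the phenoxide of 4, and the unsubstituted phenyl group is delivered as an electrophile from the trivalent iodine of 5. No transition metal is needed, so the three C–Br bonds are not exposed to oxidative addition. The reverse polarity, joining boronate 3 to an oxygen nucleophile for ring B under oxidative copper conditions, would rely on a pinacol boronate, which is a sluggish partner in that chemistry. The roles are therefore exchanged.

**4 to 1 and 2.** The C2–O bond of 4 is cut back to the C–H of 1 that lies para to the central bromine. Electrophilic substitution or deprotonation of 1 would go next to a bromine. Only a sterically governed C–H borylation with 2 reaches the single position that has no ortho substituent. The boronate 3 formed there is oxidised in the same flask. The contiguous tribromide, including the troublesome C5 bromine, is thus bought with 1 and never has to be made.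

## Alternatives that were turned down

**Alternative 1:** The O–C1' and C2'–Br bonds of ring B are disconnected together across an aryne. In the forward sense, fluoride would release the aryne from 2-(trimethylsilyl)phenyl trifluoromethanesulfonate A2. The potassium salt of 4-bromo-2-methoxyphenol A1 would add to it at oxygen, and the resulting ortho-aryl anion would have to take bromine from an electrophilic bromine donor. The product would be 4-bromo-1-(2-bromophenoxy)-2-methoxybenzene A3.
- For it: A3 already holds the C5 bromine (bought with A1) and the C2' bromine. After demethylation the free hydroxyl would direct bromine to C4 and C6, and the ether oxygen would direct one to C4'. On paper this is three steps, one fewer than the chosen route, so on step count it is the stronger plan.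
- Against it: the key step is a three-component capture in which the transient aryl anion is protonated by any adventitious proton source much more readily than it is brominated. The phenoxide of A1 can itself be brominated by the donor. The by-product lacking the C2' bromine would be hard to separate from A3. The closing tribromination must also distribute three equivalents over two rings without touching C3 or C6'.
- Comparison: the chosen route accepts one more step. In return its key step is a stoichiometric polar metalation with a defined intermediate and no regiochemical choice, and all three ring A bromines are in place from compound 1.

**Alternative 2:** The C5–Br bond is disconnected to a C5 amino group. That nitrogen begins as the nitro group that activates the ether-forming aromatic substitution para to it. The forward key step is a Sandmeyer-type bromodediazoniation of 2,6-dibromo-4-(2,4-dibromophenoxy)-3-methoxyaniline A4, whose two ring A bromines were directed by the amine. It would give 1,2,3-tribromo-5-(2,4-dibromophenoxy)-4-methoxybenzene A5, and demethylation would finish.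
- For it: every one of the five bromines is fixed by a classical directing effect or by the building blocks. Ring B arrives already dibrominated, and no competition between ring A and ring B arises. In regiochemical certainty this plan is stronger than the chosen one, whose last step depends on a reactivity difference between the two rings.
- Against it: it needs about five steps (ether formation, nitro reduction, dibromination, diazotization, demethylation) and a methyl protecting group. The diazonium group sits between two ortho bromines, and the aryl radical of the Sandmeyer manifold can abstract hydrogen, giving the C5–H analogue, which would be very difficult to remove from A5.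
- Comparison: the chosen route is shorter and needs no protecting group. The C5 bromine is never made, since it comes with 1, and the hydroxyl is introduced directly as the free phenol.

**Alternative 3:** Ring B itself is disconnected at C1'–C2' and C5'–C6'. In the forward sense 3,5-dibromo-2H-pyran-2-one A6 would act as an electron-poor diene towards the ynol ether 1-(ethynyloxy)-2-methoxybenzene A7 in an inverse-demand [4+2] cycloaddition. Cycloreversion of the bridged adduct with loss of the lactone bridge would aromatise ring B and give 1-(2,4-dibromophenoxy)-2-methoxybenzene A8.
- For it: ring B is born with exactly its two bromines, so ring B never has to be brominated. On that point it is stronger than the chosen route.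
- Against it: the difficulty of the target lies in ring A, and A8 carries none of the ring A bromines. Three adjacent bromines would still have to be placed at C4, C5 and C6 of a 2-alkoxyphenyl ether by electrophilic substitution. The C5 bromine would have to enter para to a weakly donating aryloxy oxygen in competition with C6 and C3. A7 is a sensitive aryl ethynyl ether that needs its own preparation, and the cycloaddition needs heat, so the count rises to about six steps.
- Comparison: the chosen route fixes the ring A pattern from the first compound and leaves for the end only the ortho/para bromination of ring B, the easier of the two halogenation problems.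

Key step: step 3

## Route

Step 1
Reactants: 1 1,2,3-tribromobenzene; 2 bis(pinacolato)diboron
Product: 4 3,4,5-tribromophenol, via aryl pinacol boronate 3 (not isolated)
Conditions: [Ir(OMe)(cod)]2 (1.5 mol%), dtbpy (3 mol%), 2 (0.6 equiv), THF, 60 °C; evaporate; Oxone (2KHSO5·KHSO4·K2SO4), acetone/H2O, rt
Reagents that add atoms: potassium peroxymonosulfate KHSO5 (active salt of Oxone), [K+].[O-]S(=O)(=O)OO
Why: Iridium-catalysed aromatic C–H borylation is governed by sterics and should take the only C–H of 1 that has no ortho substituent, the one para to the central bromine (the future C2 of ring A), without touching C–Br bonds. The boronate 3 is then oxidised in the same flask by peroxymonosulfate through aryl migration from boron to oxygen, a known one-pot borylation and oxidation route to 3,5-disubstituted phenols.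

Step 2
Reactants: 4 3,4,5-tribromophenol; 5 diphenyliodonium trifluoromethanesulfonate
Product: 6 1,2,3-tribromo-5-phenoxybenzene
Conditions: t-BuOK (1.1 equiv), THF, 0 °C; then 5 (1.2 equiv), 40 °C
Reagents that add atoms: none
Why: This is the metal-free O-arylation of a phenoxide with a diaryliodonium salt: the phenoxide of 4 replaces triflate on trivalent iodine, and the aryloxy(diphenyl)iodane collapses by ligand coupling to the diaryl ether and iodobenzene. The phenoxide of 4 has both ortho positions free, and with no transition metal present the three C–Br bonds are not at risk.

Step 3
Reactants: 6 1,2,3-tribromo-5-phenoxybenzene
Product: 9 2,3,4-tribromo-6-phenoxyphenol, via arylmagnesium chloride 7 (not isolated), via dimethyl arylboronate 8 (not isolated)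
Conditions: TMPMgCl·LiCl (1.2 equiv), THF, −30 °C; B(OMe)3 (2 equiv), −30 °C → rt; AcOH, 30% aq. H2O2, 0 °C → rt
Reagents that add atoms: hydrogen peroxide, OO (hydroxyl oxygen of 9); TMPMgCl·LiCl, CC1(C)CCCC(C)(C)N1[Mg]Cl.[Li+].[Cl-] (MgCl of 7 only); trimethyl borate, COB(OC)OC (B(OMe)2 of 8 only)
Why: The hindered amide of TMPMgCl·LiCl, held near the ether oxygen by coordination, should remove one of the two equivalent ring A protons that sit between the phenoxy oxygen and a bromine and are further acidified by the meta and para bromines, giving arylmagnesium chloride 7. This is a directed ortho-magnesiation of a polybromoarene, a known reaction type for hindered magnesium amides; at −30 °C the covalent C–Mg bond should neither expel the neighbouring bromide to an aryne nor enter bromine–magnesium exchange, so halogen migration is not expected. B(OMe)3 captures 7 at carbon to give boronate 8, hydroperoxide then adds to boron and triggers the 1,2-shift of the aryl group from boron to oxygen, and hydrolysis of the resulting aryl borate frees phenol 9. No ring is closed and no stereocenter is formed. The step needs site selectivity among seven aromatic C–H bonds: the mirror plane through C2 and C5 makes the two ring A sites identical, and the five phenyl hydrogens of ring B have at most one ortho heteroatom and no bromine, so they are far less acidic. Keeping ring B free of bromine at this stage removes a C3'–H flanked by two bromines that would otherwise compete.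

Step 4
Reactants: 9 2,3,4-tribromo-6-phenoxyphenol
Product: 10 2,3,4-tribromo-6-(2,4-dibromophenoxy)phenol
Conditions: Br2 (2.1 equiv), AcOH, rt → 50 °C; aq. Na2SO3 quench
Reagents that add atoms: bromine, BrBr
Why: This is an electrophilic aromatic bromination: in 9 all positions ortho and para to the hydroxyl are occupied and C3–H of ring A is crowded and sits on a ring with three deactivating bromines, so Br2 should attack the phenyl ring para (C4') and then ortho (C2') to the ether oxygen. After two bromines the last open ortho site C6' is meta to both of them and reacts much more slowly, which should let the reaction stop at 10.

## Compound list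

1 | 1,2,3-tribromobenzene | Brc1cccc(Br)c1Br | starting material
2 | bis(pinacolato)diboron | CC1(C)OB(OC1(C)C)B1OC(C)(C)C(C)(C)O1 | starting material
3 | 4,4,5,5-tetramethyl-2-(3,4,5-tribromophenyl)-1,3,2-dioxaborolane | CC1(C)OB(OC1(C)C)c1cc(Br)c(Br)c(Br)c1 | intermediate
4 | 3,4,5-tribromophenol | Oc1cc(Br)c(Br)c(Br)c1 | intermediate
5 | diphenyliodonium trifluoromethanesulfonate | [O-]S(=O)(=O)C(F)(F)F.c1ccc(cc1)[I+]c1ccccc1 | starting material
6 | 1,2,3-tribromo-5-phenoxybenzene | Brc1cc(Oc2ccccc2)cc(Br)c1Br | intermediate
7 | (2,3,4-tribromo-6-phenoxyphenyl)magnesium chloride (LiCl complex, LiCl not drawn) | Cl[Mg]c1c(Oc2ccccc2)cc(Br)c(Br)c1Br | intermediate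
8 | dimethyl (2,3,4-tribromo-6-phenoxyphenyl)boronate | COB(OC)c1c(Oc2ccccc2)cc(Br)c(Br)c1Br | intermediate
9 | 2,3,4-tribromo-6-phenoxyphenol | Oc1c(Oc2ccccc2)cc(Br)c(Br)c1Br | intermediate
10 | 2,3,4-tribromo-6-(2,4-dibromophenoxy)phenol | Oc1c(Oc2ccc(Br)cc2Br)cc(Br)c(Br)c1Br | target

## Step count and risk

Total steps: 4. Longest linear sequence: 4 steps (1 → 4 → 6 → 9 → 10).

**Step 3 (key step).** The most likely failure is slow deprotonation at the low temperature needed for the ortho-bromo arylmagnesium 7 to survive. If the mixture is warmed to force conversion, 7 may lose magnesium halide to an aryne, which then adds amide or oligomerises. Fallback, setting out from 4 and returning at 9: phenol 4 would be iodinated once at one of its two equivalent ortho positions (N-iodosuccinimide, cat. TsOH, MeCN) to give 3,4,5-tribromo-2-iodophenol F1. This would be O-phenylated with 5 under the conditions of step 2 to give 1,2,3-tribromo-4-iodo-5-phenoxybenzene F2. Iodine–magnesium exchange with iPrMgCl·LiCl in THF at −78 °C, which is much faster for C–I than for C–Br, would then generate the same arylmagnesium 7 at a temperature where it is stable. Capture with B(OMe)3 and oxidation with H2O2 as in step 3 would give 9. The carbon–magnesium bond is thus made from a halogen handle set by electrophilic substitution and not by C–H deprotonation.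

**Step 4.** The second bromination (C2', on a ring already deactivated by the C4' bromine) is sluggish. Forcing it may lead to a third bromination at C6' or at C3 of ring A, or to oxidation of the free phenol by Br2, and mixtures of tetra-, penta- and hexabromides would be hard to separate. Fallback, setting out from 9 and returning at 10: 9 would be acetylated (Ac2O, pyridine) to give 2,3,4-tribromo-6-phenoxyphenyl acetate F3. The ester shields the phenol from oxidation and deactivates ring A further. Bromination could then be driven with Br2 (2.1 equiv) and catalytic FeBr3 in CH2Cl2 to give 2,3,4-tribromo-6-(2,4-dibromophenoxy)phenyl acetate F4. Methanolysis (K2CO3, MeOH, rt) would release 10.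

**Step 2.** The tribromophenoxide of 4 is a weak nucleophile, so ligand coupling on iodine may be slow and base-induced decomposition of 5 may compete. Fallback, setting out from 4 and returning at 6: a Chan–Lam coupling of 4 with phenylboronic acid mediated by Cu(OAc)2 (pyridine, 4 Å molecular sieves, CH2Cl2, air, rt). Here the copper carries the unhalogenated phenyl group and the reaction runs at room temperature, so the C–Br bonds should be safe. This way makes no compound outside the list (F0).

## Further compounds

F1 | step 3 | 3,4,5-tribromo-2-iodophenol | Oc1cc(Br)c(Br)c(Br)c1I
F2 | step 3 | 1,2,3-tribromo-4-iodo-5-phenoxybenzene | Ic1c(Oc2ccccc2)cc(Br)c(Br)c1Br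
F3 | step 4 | 2,3,4-tribromo-6-phenoxyphenyl acetate | CC(=O)Oc1c(Oc2ccccc2)cc(Br)c(Br)c1Br
F4 | step 4 | 2,3,4-tribromo-6-(2,4-dibromophenoxy)phenyl acetate | CC(=O)Oc1c(Oc2ccc(Br)cc2Br)cc(Br)c(Br)c1Br
F0 | step 2 | none | none
A1 | alternative 1 | 4-bromo-2-methoxyphenol | COc1cc(Br)ccc1O
A2 | alternative 1 | 2-(trimethylsilyl)phenyl trifluoromethanesulfonate | C[Si](C)(C)c1ccccc1OS(=O)(=O)C(F)(F)F
A3 | alternative 1 | 4-bromo-1-(2-bromophenoxy)-2-methoxybenzene | COc1cc(Br)ccc1Oc1ccccc1Br
A4 | alternative 2 | 2,6-dibromo-4-(2,4-dibromophenoxy)-3-methoxyaniline | COc1c(Br)c(N)c(Br)cc1Oc1ccc(Br)cc1Br
A5 | alternative 2 | 1,2,3-tribromo-5-(2,4-dibromophenoxy)-4-methoxybenzene | COc1c(Br)c(Br)c(Br)cc1Oc1ccc(Br)cc1Br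
A6 | alternative 3 | 3,5-dibromo-2H-pyran-2-one | O=c1occ(Br)cc1Br
A7 | alternative 3 | 1-(ethynyloxy)-2-methoxybenzene | COc1ccccc1OC#C
A8 | alternative 3 | 1-(2,4-dibromophenoxy)-2-methoxybenzene | COc1ccccc1Oc1ccc(Br)cc1Br
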